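Early in the summer run, at 6.00 min, target stands at 3% and cross product at 10% of the charged starting material, so you can treat the flask as a flow divider with two outlets.

| flask | starting material | partner | second substrate | temperature | remark | time |
|---|---|---|---|---|---|---|
| summer | 0.11 M | 0.0486 M | 0.054 M | 100 °C | run made earlier |  |
| maple | 0.054 M | 0.0486 M | 0.0540 M | 100 °C |  | 6.0 h |
| larch | 0.054 M | 0.0486 M | 0.0540 M | 70 °C |  | 6.0 h |

summer run (percent of the starting material charged)

| time / min | target / % | cross product / % |
|---|---|---|
| 6.00 | 3 | 10 |
| 10.0 | 7 | 19 |
| 20.0 | 10 | 27 |
| 40.0 | 16 | 31 |
| 80.0 | 15 | 36 |

(readings scatter by 1.5 percentage points)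

* which flask leads in share of target in all that became target or cross product or over-reaction product ("all alike" within 1.5 percentage points) (maple / larch / all alike)
* share of target in all that became target or cross product or over-reaction product, maple
* share of target in all that became target or cross product or over-reaction product, larch

My assumption is that target forms with partner and cross product with second substrate, each taking one starting material. Their ratio then follows partner per second substrate. That ratio moves along the curve, but I replace it by its charged value, 0.900, and let one constant absorb the difference. Target per cross product at the last reading, divided by charged partner per second substrate, is the split factor (a selectivity factor), 0.463. Target's share of the two reads 27.0% at 20.0 min, 34.0% at 40.0 min and 29.4% at 80.0 min, but each reading carries a scatter of 1.5 percentage points, so these readings do not show the price of this shortcut.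

Now turn the settings. Starting material is cut to half, and under my assumption it cancels from the ratio. Partner per second substrate stays as charged, so my share for maple is 29.4%. The longer time I leave out, taking the ratio as the last reading has it. Temperature is not shown by these runs, so keeping that share for larch is a guess.

The forecast says all alike: 22% for maple (14% to 33%) and 22% for larch (11% to 36%). Its ground is "If target formation is first order in it while cross product formation is not, the ratio halves", so my maple figure stands above its own.

| flask | target | cross product | over-reaction product | share of target | split factor |
|---|---|---|---|---|---|
| maple | 22.3% | 53.2% | 4.31% | 28.0% | 0.466 |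
| larch | 13.0% | 48.4% | 0.563% | 21.0% | 0.299 |

    starting material + partner → target (k = 0.190 M⁻¹ min⁻¹, Ea = 82.0 kJ mol⁻¹)
    second substrate + partner → second product (k = 0.370 M⁻¹ min⁻¹, Ea = 82.0 kJ mol⁻¹)
    starting material + second substrate → cross product (k = 0.520 M⁻¹ min⁻¹, Ea = 66.0 kJ mol⁻¹)
    partner + target → over-reaction product (k = 0.0470 M⁻¹ min⁻¹, Ea = 75.0 kJ mol⁻¹)
    2 starting material → self-condensation product (k = 0.0620 M⁻¹ min⁻¹, Ea = 96.0 kJ mol⁻¹)
    (constants at 100 °C)

The flasks part by 7 points, with maple ahead, where the forecast had them alike. At the start, larch sends starting material to cross product 4.8 times as fast as to target, while maple does so 3.04 times as fast. Now take the neighbour like larch but with partner per second substrate cut to 0.222. Larch's split factor gives it a share of 6.23%, and the flask gives 5.67%.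

The data are calculated from invented constants; scatter was added.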